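1. Over the first hours of the two earlier runs, at 2.5 mM and 3.8 mM of capture agent, target plus isomer of the product climbed to a level and stayed there. I wanted this flask at 5.0 min and at 4.0 h.

| flask | substrate | capture agent | remark | time |
|---|---|---|---|---|
| south | 0.25 M | 2.5 mM | run made earlier |  |
| north-west | 0.25 M | 3.8 mM | run made earlier |  |
| flask | 0.25 M | 5.00 mM |  | 4.0 h |

- south (time / h: isomer of the product / %, target / %): 0.200: 0.9, 19.3; 0.667: 2.1, 63.6; 1.00: 2.7, 75.5; 2.00: 3.6, 81.7; 2.50: 4.6, 81.7; 3.00: 4.4, 81.4
- north-west (time / h: isomer of the product / %, target / %): 0.500: 1.3, 52.2; 1.00: 2.9, 75.0; 1.50: 3.7, 79.8; 2.00: 3.8, 81.2; 2.50: 4.0, 81.5; 3.00: 4.3, 81.2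

(standard deviation of a reading: 0.3 percentage points)

- share of isomer of the product in isomer of the product plus target at 5.0 min
- share of isomer of the product in isomer of the product plus target at 4.0 h
- which of isomer of the product and target there is more of at 4.0 h

- reactions considered so far: open intermediate <-> target; substrate -> open intermediate; open intermediate + capture agent -> trapped intermediate; open intermediate <-> isomer of the product

2. I worked with the fraction left. In the south run the sum of the two products averaged 1.01 /h, as a fraction of the charge, over the first 0.200 h. The last readings of both runs put the level at 85.7% of the charge.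

3. In the north-west run the gap under that level was 32 percentage points at 0.500 h and 7.8 points at 1.00 h. It therefore shrank at 2.85 /h, which leaves 0.45 points at 2.00 h. That is the knee.

4. The earliest readings, at 0.200 h, 0.500 h and 0.667 h, give an isomer share of 3.08%. I took this as the split under kinetic control and as my figure for 5.0 min.

5. Isomer stood higher at 3.00 h than at 1.00 h in the south run, and likewise in the north-west run. Its creep, the part of the charge turned into isomer per hour, read between 1.00 h and 3.00 h and averaged over both runs, was 0.00775 /h.

6. Carried on from the last readings of the two runs, the creep gives this flask an estimated isomer of 5.12% at 4.0 h. That makes a share of 5.98%, with target at 80.6%, more than isomer.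

7. The forecast gave 2.9%, 5.6% and target ahead, on the ground that “target slowly leaks to isomer through reversal”; my early share is higher than its figure, and so is my late share.

8. The flask gave 2.89% and 6.28%, with target ahead at 79.8% against 5.35% of isomer.

    open intermediate ⇌ target (K = 6.00, k = 6.80 × 10⁻⁴ /s)
    substrate → open intermediate (k = 0.00200 /s)
    open intermediate + capture agent → trapped intermediate (k = 0.00320 /M/s)
    open intermediate ⇌ isomer of the product (K = 2.30, k = 2.00 × 10⁻⁵ /s)

In this flask isomer rose at 0.00806 /h between 2.00 h and 4.00 h, against my creep of 0.00775 /h. The neighbour flask was charged with 3.00 mM of capture agent, more than the south run and less than the north-west run, so the same creep gives it 5.12% of isomer and a share of 5.98% at 4.0 h. It ended with 5.38% of isomer, and it held 1.08% of trapped intermediate against 1.80% in the flask, with its share at 6.27%.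

The data are calculated from invented constants, and the scatter is random.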